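Ring B is opened at C8–C8a. C8 is a CH(CH3) centre next to the fusion carbon C8a, and C8a lies β to the C2 oxygen of ring A. A vinyl group at C8 therefore serves twice: its terminal carbon ends as the C8 methyl after hydrogen-atom transfer, and its inner carbon bonds to C8a as a radical adding to a ring A enone. This one operation closes ring B (6-exo) and sets C8 and C8a. The precursor is a 6-methylcyclohex-2-enone (ring A) whose C4a carries the chain C5H2–C6H(OPMB)–C7H(OMOM)–C8H=CH2. The C1/C2 oxygens, the C3=C4 bond and the C5 isopropylidene follow afterwards.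

Key step: step 8

Conventions: atoms carry the target decalin numbers also in open-chain precursors (C1, C2 acetoxy carbons; C3=C4; C4a/C8a fusion; C5 isopropylidene carbon; C6 ketone; C7 carbinol; C8 methyl-bearing carbon). In bicyclic compounds β is the face of H-4a/H-8a and α the opposite face. PMB = 4-methoxybenzyl, MOM = methoxymethyl, TBS = tert-butyldimethylsilyl.
Assumption: ketal ester 1 is taken as a catalogue compound; the sense of the asymmetric deprotonation in step 5 is assigned by analogy with 4-tert-butylcyclohexanone.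
Design remark: C6 is carried as the PMB ether of the syn alcohol, because a C6 ketone beside the C7 stereocentre and the vinyl group would invite epimerization and conjugation. An electrophile would reach C1 only from the β face (wrong epimer), so both ring A oxygens are placed by hydrogen delivery from the β face (steps 12 and 14).

Step 1
Reactants: 1 ethyl 2-(1,4-dioxaspiro[4.5]decan-8-yl)acetate
Product: 2 2-(1,4-dioxaspiro[4.5]decan-8-yl)acetaldehyde
Conditions: (iBu)2AlH (1.05 equiv), CH2Cl2, −78 °C; aq. potassium sodium tartrate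
Reagents that add atoms: none
Why: Half-reduction of an ester with (iBu)2AlH at −78 °C should stop at the aldehyde oxidation level, and the ketal keeps the ring carbonyl masked for the next step.

Step 2
Reactants: 2 2-(1,4-dioxaspiro[4.5]decan-8-yl)acetaldehyde; 3 3-(methoxymethoxy)prop-1-ene
Product: 7 (2S,3S)-1-(1,4-dioxaspiro[4.5]decan-8-yl)-3-(methoxymethoxy)pent-4-en-2-ol, via (Z)-3-(methoxymethoxy)allyllithium 4 (not isolated), via (Z)-γ-(methoxymethoxy)allyl(diisopinocampheyl)borane 5 (not isolated), via diisopinocampheylborinate adduct 6 (not isolated)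
Conditions: 3, sBuLi, THF, −78 °C; (+)-Ipc2BOMe; BF3·OEt2; then 2, −78 °C; NaOH, H2O2, 0 °C to rt
Reagents that add atoms: 3-(methoxymethoxy)prop-1-ene (compound 3), C=CCOCOC
Why: Brown γ-alkoxyallylboration: the (Z)-γ-alkoxyallylborane reacts through a closed chair transition state, which gives the syn 2,3-relationship, and the isopinocampheyl groups derived from (−)-α-pinene select the aldehyde face leading to the (2S,3S) isomer, so that C7 of the target is fixed here by reagent control.

Step 3
Reactants: 7 (2S,3S)-1-(1,4-dioxaspiro[4.5]decan-8-yl)-3-(methoxymethoxy)pent-4-en-2-ol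
Product: 8 8-[(2S,3S)-2-[(4-methoxyphenyl)methoxy]-3-(methoxymethoxy)pent-4-en-1-yl]-1,4-dioxaspiro[4.5]decane
Conditions: NaH, 4-MeOC6H4CH2Cl, Bu4NI (cat.), DMF, 0 °C to rt
Reagents that add atoms: 4-methoxybenzyl chloride, COc1ccc(CCl)cc1
Why: Williamson etherification of the secondary alkoxide gives a PMB ether that should survive every later base, hydride, silyl triflate and radical step and can be removed oxidatively in the presence of acetates.

Step 4
Reactants: 8 8-[(2S,3S)-2-[(4-methoxyphenyl)methoxy]-3-(methoxymethoxy)pent-4-en-1-yl]-1,4-dioxaspiro[4.5]decane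
Product: 9 4-[(2S,3S)-2-[(4-methoxyphenyl)methoxy]-3-(methoxymethoxy)pent-4-en-1-yl]cyclohexan-1-one
Conditions: pyridinium p-toluenesulfonate (cat.), acetone/H2O, 55 °C
Reagents that add atoms: water, O
Why: Acid-catalysed ketal hydrolysis in wet acetone frees the ring ketone under conditions too mild to cleave the MOM or PMB ether.

Step 5
Reactants: 9 4-[(2S,3S)-2-[(4-methoxyphenyl)methoxy]-3-(methoxymethoxy)pent-4-en-1-yl]cyclohexan-1-one
Product: 10 {[(4R)-4-[(2S,3S)-2-[(4-methoxyphenyl)methoxy]-3-(methoxymethoxy)pent-4-en-1-yl]cyclohex-1-en-1-yl]oxy}trimethylsilane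
Conditions: (S,S)-bis(1-phenylethyl)amine, nBuLi, THF; Me3SiCl then 9, −78 °C (internal quench)
Reagents that add atoms: chlorotrimethylsilane, C[Si](C)(C)Cl
Why: Asymmetric deprotonation (desymmetrization) of the 4-substituted cyclohexanone: the chiral lithium amide removes one of the two diastereotopic axial α-protons and the enolate is trapped at once as the silyl enol ether, which sets C4a; because the side chain is already enantiopure, material from the minor sense of deprotonation is a diastereomer and can be removed after step 6.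

Step 6
Reactants: 10 {[(4R)-4-[(2S,3S)-2-[(4-methoxyphenyl)methoxy]-3-(methoxymethoxy)pent-4-en-1-yl]cyclohex-1-en-1-yl]oxy}trimethylsilane
Product: 11 (4S)-4-[(2S,3S)-2-[(4-methoxyphenyl)methoxy]-3-(methoxymethoxy)pent-4-en-1-yl]cyclohex-2-en-1-one
Conditions: Pd(OAc)2 (1.1 equiv), MeCN, rt
Reagents that add atoms: none
Why: Saegusa oxidation: the silyl enol ether forms a palladium enolate that undergoes β-hydride elimination on the side of the former enol double bond, giving the enone without touching C4a.

Step 7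
Reactants: 11 (4S)-4-[(2S,3S)-2-[(4-methoxyphenyl)methoxy]-3-(methoxymethoxy)pent-4-en-1-yl]cyclohex-2-en-1-one; 12 iodomethane
Product: 14 (4S,6R)-4-[(2S,3S)-2-[(4-methoxyphenyl)methoxy]-3-(methoxymethoxy)pent-4-en-1-yl]-6-methylcyclohex-2-en-1-one, via lithium dienolate 13 (not isolated)
Conditions: LiN(iPr)2, THF, −78 °C; MeI, −78 to −40 °C
Reagents that add atoms: iodomethane (compound 12), CI
Why: Kinetic α′-deprotonation of the enone and alkylation of the cross-conjugated lithium dienolate with MeI (enolate alkylation) should give mainly the trans-4,6 isomer by axial attack, and the C3 configuration is immaterial because C3 becomes trigonal in step 10.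

Step 8
Reactants: 14 (4S,6R)-4-[(2S,3S)-2-[(4-methoxyphenyl)methoxy]-3-(methoxymethoxy)pent-4-en-1-yl]-6-methylcyclohex-2-en-1-one
Product: 15 cis-fused decalin-2-one (4aβ-H/8aβ-H; 3β-methyl; 6β-OPMB; 7α-OMOM; 8β-methyl)
Conditions: Fe(acac)3 (0.3 equiv), PhSiH3 (2.5 equiv), EtOH/HOCH2CH2OH (5:1), 60 °C, 0.01 M
Reagents that add atoms: none
Why: An iron hydride generated from Fe(acac)3 and PhSiH3 transfers a hydrogen atom to the terminal vinyl carbon (Markovnikov, the only unconjugated alkene), which becomes the C8 methyl, and the secondary C8 radical adds to the enone β-carbon C8a; the C1 α-keto radical is then reduced to the enolate and protonated by ethanol. The closest known reaction type is the iron-hydride hydrogen-atom-transfer reductive olefin–enone coupling (radical conjugate addition), used here intramolecularly. Ring B closes in the 6-exo-trig mode, the C1=C8a bond staying outside the new ring. C8a is controlled by the tether: the four-atom chain on C4a can reach C8a only on its own face, and axial attack on the enone having C5 pseudo-equatorial gives the cis ring fusion. C8 is controlled by the chair-like transition state, in which the syn-related C6 and C7 oxygens and the C8 methyl are all equatorial (an axial methyl would point under ring A), so the methyl ends trans to the C7 oxygen and cis to H-8a. The step needs hydrogen-atom transfer to the vinyl group in preference to the enone and ring closure faster than reduction of the radical, which the electron-neutral terminal alkene, the unhindered electron-poor β-carbon and high dilution with slow silane turnover should secure.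

Step 9
Reactants: 15 cis-fused decalin-2-one (4aβ-H/8aβ-H; 3β-methyl; 6β-OPMB; 7α-OMOM; 8β-methyl)
Product: 16 trimethylsilyl enol ether of 15 having the C2=C3 double bond
Conditions: Me3SiCl, Et3N, DMF, 90 °C
Reagents that add atoms: chlorotrimethylsilane, C[Si](C)(C)Cl
Why: Silylation under equilibrating conditions (thermodynamic silyl enol ether formation) should favour the tetrasubstituted C2=C3 enol ether, which in addition relieves the axial 3-methyl group, over the C1=C2 isomer.

Step 10
Reactants: 16 trimethylsilyl enol ether of 15 having the C2=C3 double bond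
Product: 17 cis-fused C3=C4 enone (3,8β-dimethyl; 6β-OPMB; 7α-OMOM; 4aβ-H/8aβ-H; C2 ketone)
Conditions: Pd(OAc)2 (1.1 equiv), MeCN, 40 °C
Reagents that add atoms: none
Why: Saegusa oxidation of the tetrasubstituted enol ether places palladium at C3, and β-hydride elimination from the ring methylene C4 should give the conjugated endocyclic C3=C4 enone.

Step 11
Reactants: 17 cis-fused C3=C4 enone (3,8β-dimethyl; 6β-OPMB; 7α-OMOM; 4aβ-H/8aβ-H; C2 ketone)
Product: 19 2-(tert-butyldimethylsilyloxy)-1,3-diene (C1=C2 and C3=C4; TBS dienol ether of 17), via lithium dienolate 18 (not isolated)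
Conditions: LiN(iPr)2, THF, −78 °C; tBuMe2SiOTf
Reagents that add atoms: tert-butyldimethylsilyl trifluoromethanesulfonate, CC(C)(C)[Si](C)(C)OS(=O)(=O)C(F)(F)F
Why: Kinetic α′-deprotonation at C1 and O-silylation of the cross-conjugated dienolate (silyl dienol ether formation) convert the ketone into a 2-silyloxy-1,3-diene whose C1=C2 bond is the electron-rich enol ether.

Step 12
Reactants: 19 2-(tert-butyldimethylsilyloxy)-1,3-diene (C1=C2 and C3=C4; TBS dienol ether of 17)
Product: 21 1β-hydroxy-2α-(tert-butyldimethylsilyloxy) compound (C3=C4; 6β-OPMB; 7α-OMOM; 8β-methyl), via C1 alkylborane 20 (not isolated)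
Conditions: BH3·THF (1.2 equiv), THF, 0 °C; then NaOH, H2O2, 0 °C
Reagents that add atoms: hydrogen peroxide, OO
Why: Hydroboration–oxidation of a silyl enol ether: borane attacks the enol ether terminus C1 (largest HOMO coefficient, β to oxygen) and delivers hydride syn to C2 from the convex β face, anti to the pseudo-axial C8a–C8 bond, so H-2 is β and the silyloxy group α (the target C2 configuration), while oxidation with retention gives the 1β-alcohol whose configuration is corrected in steps 13 and 14.

Step 13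
Reactants: 21 1β-hydroxy-2α-(tert-butyldimethylsilyloxy) compound (C3=C4; 6β-OPMB; 7α-OMOM; 8β-methyl)
Product: 22 C1 ketone bearing the 2α-(tert-butyldimethylsilyloxy) group (C3=C4)
Conditions: Dess–Martin periodinane, NaHCO3, CH2Cl2, 0 °C; used crude
Reagents that add atoms: none
Why: Dess–Martin oxidation under buffered, non-enolizing conditions converts the 1β-alcohol into the C1 ketone, which is used crude because the α-silyloxy β,γ-unsaturated ketone could conjugate or epimerize on standing.

Step 14
Reactants: 22 C1 ketone bearing the 2α-(tert-butyldimethylsilyloxy) group (C3=C4)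
Product: 23 1α-hydroxy-2α-(tert-butyldimethylsilyloxy) compound (C3=C4; 6β-OPMB; 7α-OMOM; 8β-methyl)
Conditions: NaBH4, CeCl3·7H2O, MeOH, −78 °C
Reagents that add atoms: none
Why: Luche-type borohydride reduction: hydride adds to the C1 ketone from the β face, axially and anti to both the axial C8a–C8 bond and the α-silyloxy group (Felkin–Anh), so the new hydroxyl is 1α and cis to the C2 oxygen, which places the C1 oxygen on the concave face that direct oxygenation cannot reach.

Step 15
Reactants: 23 1α-hydroxy-2α-(tert-butyldimethylsilyloxy) compound (C3=C4; 6β-OPMB; 7α-OMOM; 8β-methyl)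
Product: 25 1α,2α-diacetate (C3=C4; 6β-OPMB; 7α-OMOM; 8β-methyl), via cis-diol 24 (not isolated)
Conditions: Bu4NF, THF, 0 °C to rt; then Ac2O, Et3N, 4-(dimethylamino)pyridine (cat.)
Reagents that add atoms: acetic anhydride, CC(=O)OC(C)=O
Why: Fluoride cleaves the allylic silyl ether and the resulting cis-diol is acetylated in the same flask under nucleophilic catalysis (desilylation then esterification), with no change at any stereocentre.

Step 16
Reactants: 25 1α,2α-diacetate (C3=C4; 6β-OPMB; 7α-OMOM; 8β-methyl)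
Product: 26 6β-alcohol (1α,2α-diacetate; 7α-OMOM)
Conditions: DDQ, CH2Cl2/pH 7 buffer, 0 °C to rt
Reagents that add atoms: none
Why: Oxidative PMB cleavage with DDQ (oxidation of the electron-rich benzyl ether and hydrolysis of the oxocarbenium ion) should free only the C6 hydroxyl, since acetates, the MOM ether and the trisubstituted alkene are inert to DDQ.

Step 17
Reactants: 26 6β-alcohol (1α,2α-diacetate; 7α-OMOM)
Product: 27 C6 ketone (1α,2α-diacetate; 7α-OMOM)
Conditions: Dess–Martin periodinane, NaHCO3, CH2Cl2, rt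
Reagents that add atoms: none
Why: Dess–Martin oxidation of the secondary alcohol gives the C6 ketone under near-neutral conditions that leave the adjacent C7 stereocentre, whose equatorial MOM ether is also the more stable epimer, untouched.

Step 18
Reactants: 27 C6 ketone (1α,2α-diacetate; 7α-OMOM); 28 acetone
Product: 30 5β-(2-hydroxypropan-2-yl) C6 ketone (aldol adduct), via lithium enolate 29 (not isolated)
Conditions: LiN(SiMe3)2, THF, −78 °C; acetone; AcOH quench at −78 °C
Reagents that add atoms: acetone (compound 28), CC(C)=O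
Why: Aldol addition: LiN(SiMe3)2 is basic enough for the ketone but not for the acetates and deprotonates the C5 methylene in preference to the alkoxy-bearing C7 methine, and the lithium enolate adds to acetone; the C5 configuration does not matter because C5 becomes trigonal in step 19.

Step 19
Reactants: 30 5β-(2-hydroxypropan-2-yl) C6 ketone (aldol adduct)
Product: 32 7-O-methoxymethyl ether of the target, via tertiary mesylate 31 (not isolated)
Conditions: MeSO2Cl, Et3N, CH2Cl2, 0 °C; then DBU, rt
Reagents that add atoms: none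
Why: Dehydration by mesylation of the tertiary alcohol and E1cB elimination with DBU removes the acidic C5 hydrogen and so gives the conjugated, tetrasubstituted isopropylidene ketone in preference to the isopropenyl isomer.

Step 20
Reactants: 32 7-O-methoxymethyl ether of the target
Product: 34 (1R,2S,4aR,7S,8R,8aS)-7-hydroxy-3,8-dimethyl-6-oxo-5-(propan-2-ylidene)-1,2,4a,5,6,7,8,8a-octahydronaphthalene-1,2-diyl diacetate (CNP0333818.1), via bromomethyl ether 33 (not isolated)
Conditions: Me2BBr, CH2Cl2, −78 °C; then aq. NaHCO3, THF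
Reagents that add atoms: none
Why: Lewis-acid cleavage of the MOM acetal with Me2BBr at −78 °C, followed by hydrolysis of the bromomethyl ether on bicarbonate work-up, frees the C7 hydroxyl under conditions that spare acetates, allylic esters and enones.

Compound list
1 | ethyl 2-(1,4-dioxaspiro[4.5]decan-8-yl)acetate | CCOC(=O)CC1CCC2(CC1)OCCO2 | starting material
2 | 2-(1,4-dioxaspiro[4.5]decan-8-yl)acetaldehyde | O=CCC1CCC2(CC1)OCCO2 | intermediate
3 | 3-(methoxymethoxy)prop-1-ene | C=CCOCOC | starting material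
4 | (Z)-3-(methoxymethoxy)allyllithium | [Li]C/C=C\OCOC | intermediate
5 | (Z)-γ-(methoxymethoxy)allyl(diisopinocampheyl)borane, isopinocampheyl groups from (−)-α-pinene | COCO/C=C\CB([C@H]1C[C@H]2C[C@H](C2(C)C)[C@@H]1C)[C@H]1C[C@H]2C[C@H](C2(C)C)[C@@H]1C | intermediate
6 | diisopinocampheylborinate of alcohol 7 | C(C1CCC2(CC1)OCCO2)[C@H](OB([C@H]1C[C@H]2C[C@H](C2(C)C)[C@@H]1C)[C@H]1C[C@H]2C[C@H](C2(C)C)[C@@H]1C)[C@@H](OCOC)C=C | intermediate
7 | (2S,3S)-1-(1,4-dioxaspiro[4.5]decan-8-yl)-3-(methoxymethoxy)pent-4-en-2-ol | C(C1CCC2(CC1)OCCO2)[C@H](O)[C@@H](OCOC)C=C | intermediate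
8 | 8-[(2S,3S)-2-[(4-methoxyphenyl)methoxy]-3-(methoxymethoxy)pent-4-en-1-yl]-1,4-dioxaspiro[4.5]decane | C(C1CCC2(CC1)OCCO2)[C@H](OCc1ccc(OC)cc1)[C@@H](OCOC)C=C | intermediate
9 | 4-[(2S,3S)-2-[(4-methoxyphenyl)methoxy]-3-(methoxymethoxy)pent-4-en-1-yl]cyclohexan-1-one | O=C1CCC(CC1)C[C@H](OCc1ccc(OC)cc1)[C@@H](OCOC)C=C | intermediate
10 | {[(4R)-4-[(2S,3S)-2-[(4-methoxyphenyl)methoxy]-3-(methoxymethoxy)pent-4-en-1-yl]cyclohex-1-en-1-yl]oxy}trimethylsilane | C[Si](C)(C)OC1=CC[C@H](C[C@H](OCc2ccc(OC)cc2)[C@@H](OCOC)C=C)CC1 | intermediate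
11 | (4S)-4-[(2S,3S)-2-[(4-methoxyphenyl)methoxy]-3-(methoxymethoxy)pent-4-en-1-yl]cyclohex-2-en-1-one | O=C1C=C[C@H](C[C@H](OCc2ccc(OC)cc2)[C@@H](OCOC)C=C)CC1 | intermediate
12 | iodomethane | CI | starting material
13 | cross-conjugated lithium dienolate of 11 (O–C2=C3) | [Li]OC1=CC[C@@H](C[C@H](OCc2ccc(OC)cc2)[C@@H](OCOC)C=C)C=C1 | intermediate
14 | (4S,6R)-4-[(2S,3S)-2-[(4-methoxyphenyl)methoxy]-3-(methoxymethoxy)pent-4-en-1-yl]-6-methylcyclohex-2-en-1-one (precursor of the key step) | O=C1C=C[C@H](C[C@H](OCc2ccc(OC)cc2)[C@@H](OCOC)C=C)C[C@H]1C | intermediate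
15 | cis-fused decalin-2-one (4aβ-H/8aβ-H; 3β-methyl; 6β-OPMB; 7α-OMOM; 8β-methyl) (product of the key step) | O=C1C[C@@H]2[C@@H](C)[C@H](OCOC)[C@@H](OCc3ccc(OC)cc3)C[C@@H]2C[C@H]1C | intermediate
16 | trimethylsilyl enol ether of 15 having the C2=C3 double bond | C1[C@@H]2[C@@H](C)[C@H](OCOC)[C@@H](OCc3ccc(OC)cc3)C[C@@H]2CC(C)=C1O[Si](C)(C)C | intermediate
17 | cis-fused C3=C4 enone (3,8β-dimethyl; 6β-OPMB; 7α-OMOM; 4aβ-H/8aβ-H; C2 ketone) | O=C1C[C@@H]2[C@@H](C)[C@H](OCOC)[C@@H](OCc3ccc(OC)cc3)C[C@@H]2C=C1C | intermediate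
18 | cross-conjugated lithium dienolate of 17 (O–C2=C1; C3=C4) | [Li]OC1=C[C@@H]2[C@@H](C)[C@H](OCOC)[C@@H](OCc3ccc(OC)cc3)C[C@@H]2C=C1C | intermediate
19 | 2-(tert-butyldimethylsilyloxy)-1,3-diene (C1=C2 and C3=C4; TBS dienol ether of 17) | CC(C)(C)[Si](C)(C)OC1=C[C@@H]2[C@@H](C)[C@H](OCOC)[C@@H](OCc3ccc(OC)cc3)C[C@@H]2C=C1C | intermediate
20 | C1 alkylborane (1β-BH2; 2α-OTBS; C3=C4) | B[C@H]1[C@@H]2[C@@H](C)[C@H](OCOC)[C@@H](OCc3ccc(OC)cc3)C[C@@H]2C=C(C)[C@@H]1O[Si](C)(C)C(C)(C)C | intermediate
21 | 1β-hydroxy-2α-(tert-butyldimethylsilyloxy) compound (C3=C4; 6β-OPMB; 7α-OMOM; 8β-methyl) | O[C@H]1[C@@H]2[C@@H](C)[C@H](OCOC)[C@@H](OCc3ccc(OC)cc3)C[C@@H]2C=C(C)[C@@H]1O[Si](C)(C)C(C)(C)C | intermediate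
22 | C1 ketone bearing the 2α-(tert-butyldimethylsilyloxy) group (C3=C4) | O=C1[C@@H]2[C@@H](C)[C@H](OCOC)[C@@H](OCc3ccc(OC)cc3)C[C@@H]2C=C(C)[C@@H]1O[Si](C)(C)C(C)(C)C | intermediate
23 | 1α-hydroxy-2α-(tert-butyldimethylsilyloxy) compound (C3=C4; 6β-OPMB; 7α-OMOM; 8β-methyl) | O[C@@H]1[C@@H]2[C@@H](C)[C@H](OCOC)[C@@H](OCc3ccc(OC)cc3)C[C@@H]2C=C(C)[C@@H]1O[Si](C)(C)C(C)(C)C | intermediate
24 | 1α,2α-diol (C3=C4; 6β-OPMB; 7α-OMOM; 8β-methyl) | O[C@@H]1[C@@H]2[C@@H](C)[C@H](OCOC)[C@@H](OCc3ccc(OC)cc3)C[C@@H]2C=C(C)[C@@H]1O | intermediate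
25 | 1α,2α-diacetate (C3=C4; 6β-OPMB; 7α-OMOM; 8β-methyl) | CC(=O)O[C@@H]1[C@@H]2[C@@H](C)[C@H](OCOC)[C@@H](OCc3ccc(OC)cc3)C[C@@H]2C=C(C)[C@@H]1OC(C)=O | intermediate
26 | 6β-alcohol (1α,2α-diacetate; 7α-OMOM) | CC(=O)O[C@@H]1[C@@H]2[C@@H](C)[C@H](OCOC)[C@@H](O)C[C@@H]2C=C(C)[C@@H]1OC(C)=O | intermediate
27 | C6 ketone (1α,2α-diacetate; 7α-OMOM) | CC(=O)O[C@@H]1[C@@H]2[C@@H](C)[C@H](OCOC)C(=O)C[C@@H]2C=C(C)[C@@H]1OC(C)=O | intermediate
28 | acetone | CC(C)=O | starting material
29 | lithium enolate of 27 (O–C6=C5) | CC(=O)O[C@@H]1[C@@H]2[C@@H](C)[C@H](OCOC)C(O[Li])=C[C@@H]2C=C(C)[C@@H]1OC(C)=O | intermediate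
30 | 5β-(2-hydroxypropan-2-yl) C6 ketone (aldol adduct; expected major C5 epimer) | CC(=O)O[C@@H]1[C@@H]2[C@@H](C)[C@H](OCOC)C(=O)[C@@H](C(C)(C)O)[C@@H]2C=C(C)[C@@H]1OC(C)=O | intermediate
31 | tertiary mesylate of 30 | CC(=O)O[C@@H]1[C@@H]2[C@@H](C)[C@H](OCOC)C(=O)[C@@H](C(C)(C)OS(C)(=O)=O)[C@@H]2C=C(C)[C@@H]1OC(C)=O | intermediate
32 | 7-O-methoxymethyl ether of the target | CC(=O)O[C@@H]1[C@@H]2[C@@H](C)[C@H](OCOC)C(=O)C(=C(C)C)[C@@H]2C=C(C)[C@@H]1OC(C)=O | intermediate
33 | 7-O-bromomethyl ether of the target | CC(=O)O[C@@H]1[C@@H]2[C@@H](C)[C@H](OCBr)C(=O)C(=C(C)C)[C@@H]2C=C(C)[C@@H]1OC(C)=O | intermediate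
34 | (1R,2S,4aR,7S,8R,8aS)-7-hydroxy-3,8-dimethyl-6-oxo-5-(propan-2-ylidene)-1,2,4a,5,6,7,8,8a-octahydronaphthalene-1,2-diyl diacetate | CC(=O)O[C@@H]1[C@@H]2[C@@H](C)[C@H](O)C(=O)C(=C(C)C)[C@@H]2C=C(C)[C@@H]1OC(C)=O | target

Total step count: 20. Longest linear sequence: 20 steps (1 to 34).

Steps most likely to fail

Step 8 (radical cyclization): the C8 radical may be reduced by the iron hydride before it closes the ring, or facial control at C8 may be incomplete. Fallback from 14: Mukaiyama hydration of the vinyl group (Co(acac)2, PhSiH3, O2) gives the C8 alcohol F1 (either C8 epimer). Appel iodination (I2, PPh3, imidazole) gives the secondary iodide F2. Slow addition of Bu3SnH and azobisisobutyronitrile in hot benzene then generates the same C8 radical in a chain process without a metal hydride nearby, and 6-exo conjugate addition returns to 15.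

Step 9 (enol ether formation): enolization towards C1 instead of C3 under equilibrating conditions would later lead to desaturation towards the ring fusion. Fallback from 14: sulfenylation of the kinetic dienolate (LiN(iPr)2; PhSSPh) gives the 6-methyl-6-(phenylthio) enone F3 (C3 configuration immaterial). The same iron-hydride cyclization gives the 3-(phenylthio) decalone F4, and NaIO4 gives the sulfoxide F5. Thermal syn-elimination (toluene, 90 °C, CaCO3) towards the ring methylene C4 returns to 17, the position of the double bond now being dictated by sulfur and not by enolization.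

Step 12 (hydroboration): borane may add to the C3=C4 bond of the diene, or the β-silyloxy borane may undergo β-elimination.

Further compounds
F1 | step 8 | C8 secondary alcohol from Markovnikov hydration of 14 (C8 epimers) | O=C1C=C[C@H](C[C@H](OCc2ccc(OC)cc2)[C@@H](OCOC)C(C)O)C[C@H]1C
F2 | step 8 | C8 secondary iodide (C8 epimers) | O=C1C=C[C@H](C[C@H](OCc2ccc(OC)cc2)[C@@H](OCOC)C(C)I)C[C@H]1C
F3 | step 9 | 6-methyl-6-(phenylthio) enone derived from 14 (C3 either configuration) | O=C1C=C[C@H](C[C@H](OCc2ccc(OC)cc2)[C@@H](OCOC)C=C)CC1(C)Sc1ccccc1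
F4 | step 9 | 3-methyl-3-(phenylthio) cis-decalin-2-one | O=C1C[C@@H]2[C@@H](C)[C@H](OCOC)[C@@H](OCc3ccc(OC)cc3)C[C@@H]2CC1(C)Sc1ccccc1
F5 | step 9 | sulfoxide of F4 | O=C1C[C@@H]2[C@@H](C)[C@H](OCOC)[C@@H](OCc3ccc(OC)cc3)C[C@@H]2CC1(C)S(=O)c1ccccc1
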